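**Strategy.** The tetrasubstituted C3=C4 alkene (lactone numbering O1, C2=O, C3, C4, C5H2) is shared by the butenolide ring and the cyclooctane ring, so cutting it together with the lactone O1–C5 bond opens both rings at once. The precursor is an acyclic chain, bent by the cis-cyclopropane, that ends in an α-phosphono carboxylic acid and a chloromethyl cyclopropyl ketone. Carbonate base should trigger carboxylate O-alkylation to an eleven-membered keto lactone and then transannular Horner–Wadsworth–Emmons olefination, forming O1–C5 and C3=C4, hence butenolide and eight-membered ring, in one operation. The stereocentres come from (R)-citronellal, an enzymatic Baeyer–Villiger desymmetrisation, a substrate-controlled cyclopropanation and one catalyst-controlled anti-allylboration.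

Key step: step 13

Atom labels used below (own numbering of the target): butenolide O1, C2 (C=O), C3, C4, C5 (OCH2); cyclooctane C3, C4, C6 and C7 (cyclopropane CH, with C12 the cyclopropane CH2), C8 (CHMe), C9 (CH2), C10 (CHOAc), C11 (CH carrying the side chain).

Assumption: the (S)-enantiomer of the phosphoric acid in step 7 is taken to be the one that directs the allyl group to the Si face of aldehyde 7; if the sense is the opposite, its antipode is used.

Step 1
Reactants: 1 4-methylcyclohexanone
Product: 2 (S)-5-methyloxepan-2-one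
Conditions: cyclohexanone monooxygenase (recombinant, Acinetobacter type), NADP+ (cat.), glucose dehydrogenase, D-glucose, air (O2), phosphate buffer pH 8, 25 °C
Reagents that add atoms: dioxygen, O=O
Why: Enzymatic Baeyer–Villiger desymmetrisation, in which the enzyme pocket chooses one of the two enantiotopic ring CH2 groups for migration, should set the methyl-bearing centre (later C8) in high enantiomeric purity.

Step 2
Reactants: 2 (S)-5-methyloxepan-2-one
Product: 4 (R)-5-methyl-6,7-dihydrooxepin-2(5H)-one, via selenide 3 (not isolated)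
Conditions: LiN(i-Pr)2, THF, −78 °C; PhSeBr; then H2O2, pyridine, CH2Cl2, 0 °C to rt
Reagents that add atoms: none
Why: α-Selenenylation of the lactone enolate and syn-elimination of the selenoxide is the standard route to an α,β-unsaturated lactone, and the ring enforces the cis alkene needed for the cyclopropane fusion (the descriptor changes only because the neighbouring carbon becomes sp2).

Step 3
Reactants: 4 (R)-5-methyl-6,7-dihydrooxepin-2(5H)-one
Product: 5 (1S,6R,7S)-6-methyl-3-oxabicyclo[5.1.0]octan-2-one
Conditions: Me3S(O)I, NaH, DMSO, rt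
Reagents that add atoms: trimethylsulfoxonium iodide, C[S+](C)(C)=O.[I-]
Why: Corey–Chaykovsky cyclopropanation (conjugate addition of the sulfoxonium ylide, then 3-exo-tet closure) can only give the cis-fused cyclopropane on a ring alkene, and the ylide should add anti to the adjacent methyl group, which sets C6 and C7 from C8.

Step 4
Reactants: 5 (1S,6R,7S)-6-methyl-3-oxabicyclo[5.1.0]octan-2-one
Product: 6 (1S,2S)-2-[(2R)-4-hydroxybutan-2-yl]-N-methoxy-N-methylcyclopropane-1-carboxamide
Conditions: MeNHOMe·HCl, i-PrMgCl, THF, −20 to 0 °C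
Reagents that add atoms: N,O-dimethylhydroxylamine hydrochloride, CNOC.Cl
Why: Aminolysis of the lactone by the chloromagnesium amide (Weinreb amide synthesis) opens the seven-membered ring without touching the stereocentres and leaves a carbonyl group that resists the bases and boranes used later.

Step 5
Reactants: 6 hydroxy Weinreb amide
Product: 7 (1S,2S)-N-methoxy-N-methyl-2-[(2R)-4-oxobutan-2-yl]cyclopropane-1-carboxamide
Conditions: TEMPO (cat.), PhI(OAc)2, CH2Cl2, rt
Reagents that add atoms: none
Why: Oxoammonium-mediated oxidation stops at the aldehyde and is neutral enough not to epimerise the cyclopropane or the β-methyl centre.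

Step 6
Reactants: 8 (R)-citronellal
Product: 9 2-[(1E,4R)-4,8-dimethylnona-1,7-dien-1-yl]-4,4,5,5-tetramethyl-1,3,2-dioxaborolane
Conditions: CH2(Bpin)2, lithium 2,2,6,6-tetramethylpiperidide, THF, −78 °C to rt
Reagents that add atoms: bis(4,4,5,5-tetramethyl-1,3,2-dioxaborolan-2-yl)methane, CC1(C)OB(CB2OC(C)(C)C(C)(C)O2)OC1(C)C
Why: Boron–Wittig olefination of the aldehyde with the lithiated geminal bis(boronate) should give the (E)-alkenylboronate, and the side-chain stereocentre, β to the carbonyl group, is not at risk.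

Step 7
Reactants: 7 aldehyde Weinreb amide, 9 alkenylboronate
Product: 11 (1S,2S)-2-[(2R,4R,5R,6R)-5-ethenyl-4-hydroxy-6,10-dimethylundec-9-en-2-yl]-N-methoxy-N-methylcyclopropane-1-carboxamide, via allylboronate 10 (not isolated)
Conditions: [Ir(cod)2]BF4 (cat.), PCy3 (cat., pre-treated with H2), (S)-3,3′-bis(2,4,6-triisopropylphenyl)-1,1′-binaphthyl-2,2′-diyl hydrogen phosphate [(S)-TRIP, cat.], 4 Å molecular sieves, 1,2-dichloroethane, rt; aqueous work-up
Reagents that add atoms: none
Why: An iridium hydride moves the double bond of 9 by one position to the (E)-γ-substituted allylboronate 10, which adds to the aldehyde through a chair-like six-membered transition state organised by the chiral phosphoric acid, so that the (E) geometry fixes the anti relation C10/C11 and the catalyst fixes the aldehyde face (tandem alkene isomerisation/asymmetric allylboration).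

Step 8
Reactants: 11 homoallylic alcohol
Product: 13 (1S,2S)-2-[(2R,4R,5R,6R)-4-hydroxy-5-(2-hydroxyethyl)-6,10-dimethylundec-9-en-2-yl]-N-methoxy-N-methylcyclopropane-1-carboxamide, via alkylborane 12 (not isolated)
Conditions: 9-BBN, THF, 0 °C to rt; then NaOH, H2O2, 0 °C
Reagents that add atoms: hydrogen peroxide, OO
Why: Hydroboration–oxidation with the bulky borane is selective for the monosubstituted vinyl group over the trisubstituted side-chain alkene and puts the hydroxyl on the terminal carbon, the future lactone carbon C2.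

Step 9
Reactants: 13 diol
Product: 14 (1S,2S)-N-methoxy-N-methyl-2-[(2R)-1-{(2R,3R)-3-[(2R)-6-methylhept-5-en-2-yl]-5-oxooxolan-2-yl}propan-2-yl]cyclopropane-1-carboxamide
Conditions: TEMPO (cat.), PhI(OAc)2, CH2Cl2, rt
Reagents that add atoms: none
Why: Oxidative lactonisation of the 1,4-diol (primary alcohol to aldehyde, lactol, lactone) masks the C10 hydroxyl and the C2 carboxyl together as a trans-γ-butyrolactone.

Step 10
Reactants: 14 trans-lactone
Product: 16 α-(diethoxyphosphoryl) lactone, via phosphonite 15 (not isolated)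
Conditions: LiN(i-Pr)2, THF, −78 °C; ClP(OEt)2, −78 °C to rt; then H2O2, 0 °C
Reagents that add atoms: diethyl chlorophosphite, CCOP(Cl)OCC; hydrogen peroxide, OO
Why: C-Phosphinylation of the lactone enolate with the trivalent phosphorus chloride and oxidation is a known route to α-phosphono lactones, and the mixture at C3 does not matter because C3 becomes sp2.

Step 11
Reactants: 16 α-phosphono lactone
Product: 19 (3R,4R,6R)-4-[(tert-butyldimethylsilyl)oxy]-2-(diethoxyphosphoryl)-6-{(1S,2S)-2-[methoxy(methyl)carbamoyl]cyclopropyl}-3-[(2R)-6-methylhept-5-en-2-yl]heptanoic acid, via hydroxy carboxylate 17 (not isolated), via bis-silyl compound 18 (not isolated)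
Conditions: LiOH·H2O, THF/H2O, 0 °C to rt, evaporation; TBSOTf, 2,6-lutidine, CH2Cl2, 0 °C; then K2CO3, THF/MeOH/H2O, rt, work-up at pH 4
Reagents that add atoms: lithium hydroxide monohydrate, [Li+].[OH-].O; tert-butyldimethylsilyl trifluoromethanesulfonate, CC(C)(C)[Si](C)(C)OS(=O)(=O)C(F)(F)F
Why: Saponification of the lactone, silylation of both the C10 hydroxyl and the carboxylate, and selective hydrolysis of the labile silyl ester should free the phosphonoacetic acid while the silyl ether prevents relactonisation onto C10.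

Step 12
Reactants: 19 silyl ether acid
Product: 20 (3R,4R,6R)-4-[(tert-butyldimethylsilyl)oxy]-6-[(1S,2S)-2-(chloroacetyl)cyclopropyl]-2-(diethoxyphosphoryl)-3-[(2R)-6-methylhept-5-en-2-yl]heptanoic acid
Conditions: LiN(SiMe3)2 (2.1 equiv), THF, −78 °C; ICH2Cl, MeLi·LiBr, −78 °C; AcOH
Reagents that add atoms: chloroiodomethane, ClCI
Why: Chloromethyllithium made in situ by iodine–lithium exchange adds once to the Weinreb amide (stable chelated tetrahedral intermediate) to give the chloromethyl ketone, while the carboxylate and the deprotonated phosphonoacetate are inert as anions (carbenoid homologation of a Weinreb amide).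

Step 13
Reactants: 20 chloromethyl ketone phosphono acid
Product: 22 tert-butyldimethylsilyl ether of alcohol 23, via keto lactone 21 (not isolated)
Conditions: Cs2CO3 (6 equiv), DMF, 60 °C, 20 added by syringe pump (final about 1 mM)
Reagents that add atoms: none
Why: Proposed new method: Cs2CO3 first forms the caesium carboxylate, which displaces chloride at C5 (SN2, 11-exo-tet) to give the eleven-membered keto lactone 21 and with it the O1–C5 bond; further carbonate deprotonates the phosphonoacetate C3–H, and the carbanion adds across the ring to the cyclopropyl ketone C4 and expels diethyl phosphate, a transannular Horner–Wadsworth–Emmons olefination that is a 5-exo-trig closure of the butenolide and in the same event closes the cyclooctane. The closest known reaction type is the one-pot butenolide synthesis from an α-halo ketone and a dialkylphosphonoacetic acid (intermolecular carboxylate alkylation, then intramolecular Horner–Wadsworth–Emmons reaction); its use with both partners in one chain, as a macrolactonisation followed by a transannular olefination, has not been shown. The eight-membered ring is therefore never closed directly but arises by contraction of the eleven-membered ring through a five-membered olefination transition state. No stereocentre is formed: C6, C7, C8, C10, C11 and the side-chain centre are carried in from 20, the C3 mixture is erased, and none of them should epimerise under carbonate conditions. The step needs intramolecular over intermolecular O-alkylation and O- over C-alkylation: slow addition at high dilution, the turn imposed by the cis-cyclopropane and the fact that only the carboxylate is ionised at the alkylation stage should secure this, and the chloromethyl ketone, whose only other α-hydrogen sits on the cyclopropane, is protected against Favorskii and aldol side reactions.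

Step 14
Reactants: 22 silyl ether
Product: 23 C10 alcohol (desacetyl target)
Conditions: HF·pyridine, pyridine, THF, 0 °C to rt
Reagents that add atoms: none
Why: Buffered fluoride cleavage of the silyl ether should leave the butenolide, the vinylcyclopropane unit and the trisubstituted alkene untouched.

Step 15
Reactants: 23 C10 alcohol
Product: 24 target CNP0018922.1
Conditions: Ac2O, DMAP (cat.), pyridine, CH2Cl2, 0 °C to rt
Reagents that add atoms: acetic anhydride, CC(=O)OC(C)=O
Why: DMAP-catalysed acylation of the secondary alcohol proceeds with retention at C10 and completes the target.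

**Compound list**

1 | 4-methylcyclohexanone | CC1CCC(=O)CC1 | starting material
2 | (S)-5-methyloxepan-2-one | C1C[C@@H](C)CCC(=O)O1 | intermediate
3 | 5-methyl-3-(phenylselanyl)oxepan-2-one (C5 as in 2, mixture at C3) | C1C[C@@H](C)CC([Se]c2ccccc2)C(=O)O1 | intermediate
4 | (R)-5-methyl-6,7-dihydrooxepin-2(5H)-one | C1C[C@@H](C)C=CC(=O)O1 | intermediate
5 | (1S,6R,7S)-6-methyl-3-oxabicyclo[5.1.0]octan-2-one (cyclopropane trans to methyl) | C1C[C@@H](C)[C@@H]2C[C@@H]2C(=O)O1 | intermediate
6 | (1S,2S)-2-[(2R)-4-hydroxybutan-2-yl]-N-methoxy-N-methylcyclopropane-1-carboxamide | OCC[C@@H](C)[C@@H]1C[C@@H]1C(=O)N(C)OC | intermediate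
7 | (1S,2S)-N-methoxy-N-methyl-2-[(2R)-4-oxobutan-2-yl]cyclopropane-1-carboxamide | O=CC[C@@H](C)[C@@H]1C[C@@H]1C(=O)N(C)OC | intermediate
8 | (R)-citronellal, (3R)-3,7-dimethyloct-6-enal | O=CC[C@H](C)CCC=C(C)C | starting material
9 | 2-[(1E,4R)-4,8-dimethylnona-1,7-dien-1-yl]-4,4,5,5-tetramethyl-1,3,2-dioxaborolane | CC1(C)OB(/C=C/C[C@H](C)CCC=C(C)C)OC1(C)C | intermediate
10 | 2-[(2E,4R)-4,8-dimethylnona-2,7-dien-1-yl]-4,4,5,5-tetramethyl-1,3,2-dioxaborolane | CC1(C)OB(C/C=C/[C@H](C)CCC=C(C)C)OC1(C)C | intermediate
11 | (1S,2S)-2-[(2R,4R,5R,6R)-5-ethenyl-4-hydroxy-6,10-dimethylundec-9-en-2-yl]-N-methoxy-N-methylcyclopropane-1-carboxamide (anti homoallylic alcohol) | O[C@@H]([C@H](C=C)[C@H](C)CCC=C(C)C)C[C@@H](C)[C@@H]1C[C@@H]1C(=O)N(C)OC | intermediate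
12 | B-alkyl-9-borabicyclo[3.3.1]nonane from 11 (boron on the terminal carbon of the former vinyl group) | O[C@@H]([C@H](CCB2C3CCCC2CCC3)[C@H](C)CCC=C(C)C)C[C@@H](C)[C@@H]1C[C@@H]1C(=O)N(C)OC | intermediate
13 | (1S,2S)-2-[(2R,4R,5R,6R)-4-hydroxy-5-(2-hydroxyethyl)-6,10-dimethylundec-9-en-2-yl]-N-methoxy-N-methylcyclopropane-1-carboxamide | O[C@@H]([C@H](CCO)[C@H](C)CCC=C(C)C)C[C@@H](C)[C@@H]1C[C@@H]1C(=O)N(C)OC | intermediate
14 | (1S,2S)-N-methoxy-N-methyl-2-[(2R)-1-{(2R,3R)-3-[(2R)-6-methylhept-5-en-2-yl]-5-oxooxolan-2-yl}propan-2-yl]cyclopropane-1-carboxamide (trans-lactone) | O=C1C[C@H]([C@H](C)CCC=C(C)C)[C@@H](C[C@@H](C)[C@@H]2C[C@@H]2C(=O)N(C)OC)O1 | intermediate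
15 | 4-(diethoxyphosphanyl) derivative of lactone 14 (phosphonite at C3, mixture) | O=C1C(P(OCC)OCC)[C@H]([C@H](C)CCC=C(C)C)[C@@H](C[C@@H](C)[C@@H]2C[C@@H]2C(=O)N(C)OC)O1 | intermediate
16 | (1S,2S)-2-[(2R)-1-{(2R,3R)-4-(diethoxyphosphoryl)-3-[(2R)-6-methylhept-5-en-2-yl]-5-oxooxolan-2-yl}propan-2-yl]-N-methoxy-N-methylcyclopropane-1-carboxamide (mixture at the phosphorus-bearing carbon) | O=C1C(P(=O)(OCC)OCC)[C@H]([C@H](C)CCC=C(C)C)[C@@H](C[C@@H](C)[C@@H]2C[C@@H]2C(=O)N(C)OC)O1 | intermediate
17 | lithium salt of the ring-opened hydroxy acid of 16 (free C10 hydroxyl, C2 carboxylate) | [Li+].[O-]C(=O)C(P(=O)(OCC)OCC)[C@H]([C@H](C)CCC=C(C)C)[C@@H](C[C@@H](C)[C@@H]1C[C@@H]1C(=O)N(C)OC)O | intermediate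
18 | tert-butyldimethylsilyl ester of acid 19 (silyl ether and silyl ester) | CC(C)(C)[Si](C)(C)OC(=O)C(P(=O)(OCC)OCC)[C@H]([C@H](C)CCC=C(C)C)[C@@H](C[C@@H](C)[C@@H]1C[C@@H]1C(=O)N(C)OC)O[Si](C)(C)C(C)(C)C | intermediate
19 | (3R,4R,6R)-4-[(tert-butyldimethylsilyl)oxy]-2-(diethoxyphosphoryl)-6-{(1S,2S)-2-[methoxy(methyl)carbamoyl]cyclopropyl}-3-[(2R)-6-methylhept-5-en-2-yl]heptanoic acid (mixture at C2) | OC(=O)C(P(=O)(OCC)OCC)[C@H]([C@H](C)CCC=C(C)C)[C@@H](C[C@@H](C)[C@@H]1C[C@@H]1C(=O)N(C)OC)O[Si](C)(C)C(C)(C)C | intermediate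
20 | (3R,4R,6R)-4-[(tert-butyldimethylsilyl)oxy]-6-[(1S,2S)-2-(chloroacetyl)cyclopropyl]-2-(diethoxyphosphoryl)-3-[(2R)-6-methylhept-5-en-2-yl]heptanoic acid (mixture at C2) | OC(=O)C(P(=O)(OCC)OCC)[C@H]([C@H](C)CCC=C(C)C)[C@@H](C[C@@H](C)[C@@H]1C[C@@H]1C(=O)CCl)O[Si](C)(C)C(C)(C)C | intermediate
21 | eleven-membered keto lactone: ester between the carboxyl group of 20 and its own C5H2 (ring O1, C5, C4(=O), C6, C7, C8, C9, C10, C11, C3, C2) | O=C1C(P(=O)(OCC)OCC)[C@H]([C@H](C)CCC=C(C)C)[C@@H](C[C@@H](C)[C@@H]2C[C@@H]2C(=O)CO1)O[Si](C)(C)C(C)(C)C | intermediate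
22 | C10 tert-butyldimethylsilyl ether of alcohol 23 (tricyclic butenolide) | CC(C)(C)[Si](C)(C)O[C@@H]1C[C@@H](C)[C@@H]2C[C@@H]2C2=C(C(=O)OC2)[C@@H]1[C@H](C)CCC=C(C)C | intermediate
23 | C10 alcohol of the target skeleton (desacetyl target) | O[C@@H]1C[C@@H](C)[C@@H]2C[C@@H]2C2=C(C(=O)OC2)[C@@H]1[C@H](C)CCC=C(C)C | intermediate
24 | CNP0018922.1: butenolide fused through C3=C4 to a cyclooctane with cis-fused cyclopropane (C6, C7), methyl at C8, acetoxy at C10 and the (2R)-6-methylhept-5-en-2-yl chain at C11 | CC(=O)O[C@@H]1C[C@@H](C)[C@@H]2C[C@@H]2C2=C(C(=O)OC2)[C@@H]1[C@H](C)CCC=C(C)C | target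

**Step count.** Total: 15 steps. Longest linear sequence: 14 steps (1–5, then 7–15, from 4-methylcyclohexanone).

**Steps most likely to fail**

Step 13 (Proposed new method). Intermolecular O-alkylation (oligomerisation) may outrun closure of the eleven-membered ring, or the sequence may stall before the transannular olefination. The fallback uses known chemistry, sets out from 19 and returns at 21 and then 22. The dilithium salt of 19 (LiN(SiMe3)2) is treated with (4-methoxybenzyloxy)methyllithium (from Bu3SnCH2OPMB and n-BuLi) to give the (4-methoxybenzyloxy)methyl ketone acid F1. DDQ in CH2Cl2/pH 7 buffer frees the α-hydroxy ketone seco-acid F2. Shiina macrolactonisation (2-methyl-6-nitrobenzoic anhydride, DMAP, high dilution), which activates the acyl carbon instead of C5, closes 21, now isolated. LiCl and DBU in MeCN (Masamune–Roush conditions) then carry out the standard intramolecular Horner–Wadsworth–Emmons butenolide closure of an α-(phosphonoacetoxy) ketone to 22.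

Step 7. The iridium hydride may move the double bond further along the chain or isomerise faster than the allylboration consumes 10, which would erode the geometric purity and hence the anti selectivity; facial control may also be weak at rt. The fallback sets out from 8 and returns at 10 and 11. Wittig methylenation of 8 (Ph3PCH3Br, KOt-Bu, THF) gives (4R)-4,8-dimethylnona-1,7-diene F3. Palladium-catalysed allylic C–H acetoxylation of the terminal alkene (Pd(OAc)2, DMSO, benzoquinone, AcOH, 40 °C) gives the linear (2E,4R)-4,8-dimethylnona-2,7-dien-1-yl acetate F4. Pd2(dba)3 and B2pin2 in DMSO convert F4 by way of the π-allyl complex into isolated, geometrically pure 10. This is combined with 7 and (S)-TRIP alone in toluene at −30 °C to give 11, with no isomerisation catalyst present.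

Step 3. The ylide may attack the lactone carbonyl (ring opening) or add with poor facial selectivity in the flexible seven-membered ring. The fallback sets out from 1 and returns at 6. Enantioselective deprotonation of 1 with lithium (S,S)-bis(1-phenylethyl)amide/LiCl and TMSCl (or the antipodal base, whichever gives the R enol ether) gives (R)-trimethyl[(4-methylcyclohex-1-en-1-yl)oxy]silane F5. Saegusa–Ito oxidation (Pd(OAc)2, MeCN) gives (R)-4-methylcyclohex-2-en-1-one F6. Corey–Chaykovsky cyclopropanation, well behaved on cyclohexenones and anti to the 4-methyl group, gives (1S,5R,6S)-5-methylbicyclo[4.1.0]heptan-2-one F7. LiN(i-Pr)2/TMSCl gives the only possible silyl enol ether F8. Ozonolysis with NaBH4 work-up cleaves the ring to (1S,2S)-2-[(2R)-4-hydroxybutan-2-yl]cyclopropane-1-carboxylic acid F9. EDC·HCl, MeNHOMe·HCl and N-methylmorpholine then give 6.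

Further compounds
F1 | step 13 | (3R,4R,6R)-4-[(tert-butyldimethylsilyl)oxy]-2-(diethoxyphosphoryl)-6-[(1S,2S)-2-{[(4-methoxyphenyl)methoxy]acetyl}cyclopropyl]-3-[(2R)-6-methylhept-5-en-2-yl]heptanoic acid | OC(=O)C(P(=O)(OCC)OCC)[C@H]([C@H](C)CCC=C(C)C)[C@@H](C[C@@H](C)[C@@H]1C[C@@H]1C(=O)COCc1ccc(OC)cc1)O[Si](C)(C)C(C)(C)C
F2 | step 13 | (3R,4R,6R)-4-[(tert-butyldimethylsilyl)oxy]-2-(diethoxyphosphoryl)-6-[(1S,2S)-2-(hydroxyacetyl)cyclopropyl]-3-[(2R)-6-methylhept-5-en-2-yl]heptanoic acid | OC(=O)C(P(=O)(OCC)OCC)[C@H]([C@H](C)CCC=C(C)C)[C@@H](C[C@@H](C)[C@@H]1C[C@@H]1C(=O)CO)O[Si](C)(C)C(C)(C)C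
F3 | step 7 | (4R)-4,8-dimethylnona-1,7-diene | C=CC[C@H](C)CCC=C(C)C
F4 | step 7 | (2E,4R)-4,8-dimethylnona-2,7-dien-1-yl acetate | CC(=O)OC/C=C/[C@H](C)CCC=C(C)C
F5 | step 3 | (R)-trimethyl[(4-methylcyclohex-1-en-1-yl)oxy]silane | C1C[C@@H](C)CC=C1O[Si](C)(C)C
F6 | step 3 | (R)-4-methylcyclohex-2-en-1-one | C1C[C@@H](C)C=CC1=O
F7 | step 3 | (1S,5R,6S)-5-methylbicyclo[4.1.0]heptan-2-one | C1C[C@@H](C)[C@@H]2C[C@@H]2C1=O
F8 | step 3 | trimethyl{[(1S,5R,6S)-5-methylbicyclo[4.1.0]hept-2-en-2-yl]oxy}silane | C1[C@@H](C)[C@@H]2C[C@@H]2C(O[Si](C)(C)C)=C1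
F9 | step 3 | (1S,2S)-2-[(2R)-4-hydroxybutan-2-yl]cyclopropane-1-carboxylic acid | OCC[C@@H](C)[C@@H]1C[C@@H]1C(=O)O
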